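**Retrosynthetic overview**

- The tetrahydrofuran ring and the C10 bromide are made last, by 5-exo bromoetherification of a C6-hydroxy oxocene across its C9=C10 alkene.
- The complete (E)-enyne side chain comes from opening a C5–C6 terminal epoxide with an (E)-enynyllithium (fragment C); this also frees the C6 hydroxyl.
- The eight-membered ring is formed first, by ring-closing metathesis of a bis-allyl ether (C9=C10).
- C12 is built by ester reduction, reagent-controlled allylation and Appel inversion; the C7–O–C13 ether comes from SN2 of an epoxy alkoxide (fragment A) on an α-triflyloxy ester (fragment B).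
- Fragment A comes from (±)-hexa-1,5-dien-3-ol, fragment B from L-2-aminobutanoic acid, fragment C from propargyl alcohol.

Assumption: positions are named by the C15 chain (C1 = alkyne CH, C15 = methyl), so the target is (3E,6S,7S,9S,10S,12S,13R) with ether bridges C6–O–C9 and C7–O–C13.

**Route**

Step 1
Reactants: 1 (±)-hexa-1,5-dien-3-ol
Product: 2 (1R)-1-[(2S)-oxiran-2-yl]but-3-en-1-ol
Conditions: Ti(OiPr)4, D-(−)-diisopropyl tartrate, t-BuOOH (0.6 equiv), 4 Å molecular sieves, CH2Cl2, −20 °C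
Reagents that add atoms: tert-butyl hydroperoxide, CC(C)(C)OO
Why: Sharpless kinetic resolution: the titanium–D-tartrate catalyst epoxidises only the allylic vinyl group of the fast-reacting (R)-alcohol and gives the erythro epoxy alcohol, which sets C6 as S.

Step 2
Reactants: 2 (1R)-1-[(2S)-oxiran-2-yl]but-3-en-1-ol
Product: 3 (1S)-1-[(2S)-oxiran-2-yl]but-3-en-1-yl 4-nitrobenzoate
Conditions: 4-O2NC6H4CO2H, PPh3, DIAD, THF, 0 °C → rt
Reagents that add atoms: 4-nitrobenzoic acid, OC(=O)c1ccc(cc1)[N+](=O)[O-]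
Why: Mitsunobu reaction: SN2 displacement of the activated carbinol by the carboxylate inverts C7 to S, making the C6/C7 oxygens threo while the epoxide is untouched.

Step 3
Reactants: 3 (1S)-1-[(2S)-oxiran-2-yl]but-3-en-1-yl 4-nitrobenzoate
Product: 4 (1S)-1-[(2S)-oxiran-2-yl]but-3-en-1-ol
Conditions: K2CO3 (cat.), MeOH, 0 °C
Reagents that add atoms: none
Why: Base-catalysed transesterification of the activated aryl ester is fast at 0 °C, where Payne migration and epoxide methanolysis are slow; no stereocentre is touched.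

Step 4
Reactants: 5 L-2-aminobutanoic acid
Product: 6 (S)-2-hydroxybutanoic acid
Conditions: NaNO2, 1 M H2SO4, 0 °C → rt
Reagents that add atoms: water, O
Why: Diazotisation with carboxylate participation (α-lactone, double inversion) replaces NH2 by OH with net retention.

Step 5
Reactants: 6 (S)-2-hydroxybutanoic acid
Product: 7 methyl (S)-2-hydroxybutanoate
Conditions: MeOH, H2SO4 (cat.), reflux
Reagents that add atoms: methanol, CO
Why: Fischer esterification; the stereocentre is not involved.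

Step 6
Reactants: 7 methyl (S)-2-hydroxybutanoate
Product: 8 methyl (S)-2-{[(trifluoromethyl)sulfonyl]oxy}butanoate
Conditions: Tf2O, 2,6-lutidine, CH2Cl2, −78 → 0 °C, used at once
Reagents that add atoms: trifluoromethanesulfonic anhydride, FC(F)(F)S(=O)(=O)OS(=O)(=O)C(F)(F)F
Why: O-sulfonylation of the α-hydroxy ester with retention gives a secondary electrophile that the adjacent ester activates for SN2.

Step 7
Reactants: 4 (1S)-1-[(2S)-oxiran-2-yl]but-3-en-1-ol; 8 methyl (S)-2-{[(trifluoromethyl)sulfonyl]oxy}butanoate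
Product: 10 methyl (2R)-2-{[(1S)-1-[(2S)-oxiran-2-yl]but-3-en-1-yl]oxy}butanoate, via sodium alkoxide 9 (not isolated)
Conditions: NaN(SiMe3)2, THF, −78 °C; then 8, −78 → −30 °C
Reagents that add atoms: none
Why: Williamson-type SN2 of the alkoxide on the α-triflyloxy ester goes with clean inversion (C13 becomes R) at temperatures where Payne migration and E2 are slow.

Step 8
Reactants: 10 methyl (2R)-2-{[(1S)-1-[(2S)-oxiran-2-yl]but-3-en-1-yl]oxy}butanoate
Product: 11 (2R)-2-{[(1S)-1-[(2S)-oxiran-2-yl]but-3-en-1-yl]oxy}butanal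
Conditions: i-Bu2AlH (1.1 equiv), CH2Cl2, −78 °C; MeOH, aqueous potassium sodium tartrate work-up; used crude
Reagents that add atoms: none
Why: Partial reduction of an α-alkoxy ester stops at the chelated tetrahedral aluminate, which gives the aldehyde on work-up without epimerising C13 or touching the epoxide.

Step 9
Reactants: 11 (2R)-2-{[(1S)-1-[(2S)-oxiran-2-yl]but-3-en-1-yl]oxy}butanal
Product: 12 (4R,5R)-5-{[(1S)-1-[(2S)-oxiran-2-yl]but-3-en-1-yl]oxy}hept-1-en-4-ol
Conditions: salt-free (+)-Ipc2B(allyl), Et2O, −78 °C; NaOH, H2O2 work-up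
Reagents that add atoms: (+)-B-allyldiisopinocampheylborane, C=CCB([C@H]1C[C@H]2C[C@@H]([C@@H]1C)C2(C)C)[C@H]1C[C@H]2C[C@@H]([C@@H]1C)C2(C)C
Why: Brown asymmetric allylboration: the reagent delivers allyl to the Re face through a chair transition state, setting C12 as R (threo to C13) against the weaker substrate bias, with no Lewis acid to open the epoxide.

Step 10
Reactants: 12 (4R,5R)-5-{[(1S)-1-[(2S)-oxiran-2-yl]but-3-en-1-yl]oxy}hept-1-en-4-ol
Product: 13 (2S)-2-[(1S)-1-{[(3R,4S)-4-bromohept-6-en-3-yl]oxy}but-3-en-1-yl]oxirane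
Conditions: CBr4, PPh3, 2,6-lutidine, CH2Cl2, 0 °C → rt
Reagents that add atoms: carbon tetrabromide, BrC(Br)(Br)Br
Why: Appel reaction: bromide displaces the alkoxyphosphonium by SN2 with inversion, giving the (S)-bromide at C12 under buffered neutral conditions that epoxy alcohols are known to survive.

Step 11
Reactants: 13 (2S)-2-[(1S)-1-{[(3R,4S)-4-bromohept-6-en-3-yl]oxy}but-3-en-1-yl]oxirane
Product: 14 (2R,3S,5Z,8S)-3-bromo-2-ethyl-8-[(2S)-oxiran-2-yl]-3,4,7,8-tetrahydro-2H-oxocine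
Conditions: second-generation Grubbs catalyst (H2IMes)(PCy3)Cl2Ru=CHPh (5 mol %), CH2Cl2 (2 mM), 40 °C
Reagents that add atoms: none
Why: Ring-closing metathesis: gauche preferences of the vicinal C–O/C–Br and C–O/C–O bonds hold the two allyl groups close, so the diene closes to the eight-membered (Z)-ether with loss of ethene; bromide and epoxide are inert.

Step 12
Reactants: 15 prop-2-yn-1-ol
Product: 17 3-(trimethylsilyl)prop-2-yn-1-ol, via bis-silyl ether 16 (not isolated)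
Conditions: n-BuLi (2.1 equiv), THF, −78 °C; Me3SiCl (2.2 equiv), → rt; then 1 M HCl, rt
Reagents that add atoms: chlorotrimethylsilane, C[Si](C)(C)Cl
Why: Double deprotonation and silylation at O and C, then selective acid cleavage of the labile O–Si bond, leaves the C-silylated alkyne.

Step 13
Reactants: 17 3-(trimethylsilyl)prop-2-yn-1-ol
Product: 18 3-(trimethylsilyl)prop-2-ynal
Conditions: MnO2 (activated, excess), CH2Cl2, rt; used as solution
Reagents that add atoms: none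
Why: Selective oxidation of a propargylic alcohol to the ynal on MnO2 without over-oxidation.

Step 14
Reactants: 18 3-(trimethylsilyl)prop-2-ynal
Product: 19 [(3E)-4-iodobut-3-en-1-yn-1-yl]trimethylsilane
Conditions: CrCl2 (6 equiv), CHI3 (2 equiv), THF, 0 °C
Reagents that add atoms: iodoform, IC(I)I
Why: Takai olefination: the geminal dichromium species adds to the aldehyde and eliminates to the (E)-vinyl iodide; a minor Z isomer is removed by chromatography.

Step 15
Reactants: 14 (2R,3S,5Z,8S)-3-bromo-2-ethyl-8-[(2S)-oxiran-2-yl]-3,4,7,8-tetrahydro-2H-oxocine; 19 [(3E)-4-iodobut-3-en-1-yn-1-yl]trimethylsilane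
Product: 21 (1S,3E)-1-[(2S,4Z,7S,8R)-7-bromo-8-ethyl-3,6,7,8-tetrahydro-2H-oxocin-2-yl]-6-(trimethylsilyl)hex-3-en-5-yn-1-ol, via enynyllithium 20 (not isolated)
Conditions: 19 (1.5 equiv), t-BuLi (3.0 equiv), Et2O, −78 °C; then 14, BF3·OEt2 (1.5 equiv), THF, −78 °C
Reagents that add atoms: none
Why: Iodine–lithium exchange keeps the E geometry, and BF3-promoted SN2 opening of the terminal epoxide at C5 joins the side chain and frees the C6 hydroxyl (S, unchanged); the secondary bromide is inert at −78 °C.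

Step 16
Reactants: 21 (1S,3E)-1-[(2S,4Z,7S,8R)-7-bromo-8-ethyl-3,6,7,8-tetrahydro-2H-oxocin-2-yl]-6-(trimethylsilyl)hex-3-en-5-yn-1-ol
Product: 22 (1S,3E)-1-[(2S,4Z,7S,8R)-7-bromo-8-ethyl-3,6,7,8-tetrahydro-2H-oxocin-2-yl]hex-3-en-5-yn-1-ol
Conditions: K2CO3 (cat.), MeOH, 0 °C → rt
Reagents that add atoms: none
Why: Methoxide-mediated protodesilylation of the alkynylsilane is much faster than any substitution or elimination of the secondary bromide.

Step 17
Reactants: 22 (1S,3E)-1-[(2S,4Z,7S,8R)-7-bromo-8-ethyl-3,6,7,8-tetrahydro-2H-oxocin-2-yl]hex-3-en-5-yn-1-ol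
Product: 23 (1S,3R,4S,6S,7S,9S)-4,6-dibromo-3-ethyl-9-[(2E)-pent-2-en-4-yn-1-yl]-2,8-dioxabicyclo[5.2.1]decane
Conditions: NBS (1.2 equiv), CH2Cl2, 0 °C → rt, dark
Reagents that add atoms: N-bromosuccinimide, BrN1C(=O)CCC1=O
Why: Bromoetherification: the electron-rich ring alkene forms a bromonium ion that the C6 hydroxyl opens 5-exo at C9 on its own face, so anti addition sets C9 (S) and C10 (S); the conjugated enyne is too electron-poor to compete.

**Compound list**

1 | (±)-hexa-1,5-dien-3-ol | C=CCC(O)C=C | starting material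
2 | (1R)-1-[(2S)-oxiran-2-yl]but-3-en-1-ol | C=CC[C@@H](O)[C@@H]1CO1 | intermediate
3 | (1S)-1-[(2S)-oxiran-2-yl]but-3-en-1-yl 4-nitrobenzoate | C=CC[C@H](OC(=O)c1ccc(cc1)[N+](=O)[O-])[C@@H]2CO2 | intermediate
4 | (1S)-1-[(2S)-oxiran-2-yl]but-3-en-1-ol (fragment A) | C=CC[C@H](O)[C@@H]1CO1 | intermediate
5 | L-2-aminobutanoic acid | CC[C@H](N)C(=O)O | starting material
6 | (S)-2-hydroxybutanoic acid | CC[C@H](O)C(=O)O | intermediate
7 | methyl (S)-2-hydroxybutanoate | CC[C@H](O)C(=O)OC | intermediate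
8 | methyl (S)-2-{[(trifluoromethyl)sulfonyl]oxy}butanoate (fragment B) | CC[C@H](OS(=O)(=O)C(F)(F)F)C(=O)OC | intermediate
9 | sodium (1S)-1-[(2S)-oxiran-2-yl]but-3-en-1-olate | C=CC[C@H]([O-])[C@@H]1CO1.[Na+] | intermediate
10 | methyl (2R)-2-{[(1S)-1-[(2S)-oxiran-2-yl]but-3-en-1-yl]oxy}butanoate | CC[C@@H](O[C@@H](CC=C)[C@@H]1CO1)C(=O)OC | intermediate
11 | (2R)-2-{[(1S)-1-[(2S)-oxiran-2-yl]but-3-en-1-yl]oxy}butanal | CC[C@@H](O[C@@H](CC=C)[C@@H]1CO1)C=O | intermediate
12 | (4R,5R)-5-{[(1S)-1-[(2S)-oxiran-2-yl]but-3-en-1-yl]oxy}hept-1-en-4-ol | CC[C@@H](O[C@@H](CC=C)[C@@H]1CO1)[C@H](O)CC=C | intermediate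
13 | (2S)-2-[(1S)-1-{[(3R,4S)-4-bromohept-6-en-3-yl]oxy}but-3-en-1-yl]oxirane | CC[C@@H](O[C@@H](CC=C)[C@@H]1CO1)[C@@H](Br)CC=C | intermediate
14 | (2R,3S,5Z,8S)-3-bromo-2-ethyl-8-[(2S)-oxiran-2-yl]-3,4,7,8-tetrahydro-2H-oxocine | CC[C@@H]1[C@@H](Br)C/C=C\C[C@H](O1)[C@@H]2CO2 | intermediate
15 | prop-2-yn-1-ol | C#CCO | starting material
16 | trimethyl{3-[(trimethylsilyl)oxy]prop-1-yn-1-yl}silane | C[Si](C)(C)C#CCO[Si](C)(C)C | intermediate
17 | 3-(trimethylsilyl)prop-2-yn-1-ol | C[Si](C)(C)C#CCO | intermediate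
18 | 3-(trimethylsilyl)prop-2-ynal | C[Si](C)(C)C#CC=O | intermediate
19 | [(3E)-4-iodobut-3-en-1-yn-1-yl]trimethylsilane (fragment C) | C[Si](C)(C)C#C/C=C/I | intermediate
20 | [(1E)-4-(trimethylsilyl)but-1-en-3-yn-1-yl]lithium | [Li]/C=C/C#C[Si](C)(C)C | intermediate
21 | (1S,3E)-1-[(2S,4Z,7S,8R)-7-bromo-8-ethyl-3,6,7,8-tetrahydro-2H-oxocin-2-yl]-6-(trimethylsilyl)hex-3-en-5-yn-1-ol | CC[C@@H]1[C@@H](Br)C/C=C\C[C@H](O1)[C@@H](O)C/C=C/C#C[Si](C)(C)C | intermediate
22 | (1S,3E)-1-[(2S,4Z,7S,8R)-7-bromo-8-ethyl-3,6,7,8-tetrahydro-2H-oxocin-2-yl]hex-3-en-5-yn-1-ol | CC[C@@H]1[C@@H](Br)C/C=C\C[C@H](O1)[C@@H](O)C/C=C/C#C | intermediate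
23 | (1S,3R,4S,6S,7S,9S)-4,6-dibromo-3-ethyl-9-[(2E)-pent-2-en-4-yn-1-yl]-2,8-dioxabicyclo[5.2.1]decane | C#C/C=C/C[C@@H]1O[C@H]2C[C@@H]1O[C@H](CC)[C@@H](Br)C[C@@H]2Br | target

**Step count**

Total step count: 17.
Longest linear sequence: 11 steps (steps 1–3, 7–11, 15–17; the line through steps 4–6 is equally long).

**Steps most likely to fail, with fallbacks**

Step 7 (ether formation). The hindered alkoxide may cause E2 of the triflate, attack its ester, or undergo Payne migration. The fallback uses an α-bromo carboxylate as the electrophile and sets out from 4 and 5. Diazotisation of 5 in aqueous HBr/KBr with NaNO2 at 0 °C gives, with retention, (S)-2-bromobutanoic acid F1. The sodium alkoxide of 4 (NaH, 2.2 equiv, THF, 0 °C → rt) displaces bromide from the sodium carboxylate of F1 with inversion. The carboxylate shields the carbonyl and slows elimination, giving (2R)-2-{[(1S)-1-[(2S)-oxiran-2-yl]but-3-en-1-yl]oxy}butanoic acid F2. Esterification with Me3SiCHN2 in MeOH/toluene returns to the route at 10.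

Step 10 (Appel bromination beside an epoxide). Bromide may open the epoxide, or the alkoxyphosphonium may eliminate toward the allylic position. The fallback moves the bromination to the end, when neither the epoxide nor a free C6 hydroxyl remains, and sets out from 12. Ring-closing metathesis of 12 with the same catalyst gives (2R,3R,5Z,8S)-2-ethyl-8-[(2S)-oxiran-2-yl]-3,4,7,8-tetrahydro-2H-oxocin-3-ol F3. Opening with 20 and BF3·OEt2 (one extra equivalent of 20 for the free hydroxyl) gives (2R,3R,5Z,8S)-2-ethyl-8-[(1S,3E)-1-hydroxy-6-(trimethylsilyl)hex-3-en-5-yn-1-yl]-3,4,7,8-tetrahydro-2H-oxocin-3-ol F4. K2CO3 in MeOH gives (2R,3R,5Z,8S)-2-ethyl-8-[(1S,3E)-1-hydroxyhex-3-en-5-yn-1-yl]-3,4,7,8-tetrahydro-2H-oxocin-3-ol F5. NBS closes the tetrahydrofuran by 5-exo attack of the C6 hydroxyl, which should outrun 5-endo attack by the C12 hydroxyl, to give (1S,3R,4R,6S,7S,9S)-6-bromo-3-ethyl-9-[(2E)-pent-2-en-4-yn-1-yl]-2,8-dioxabicyclo[5.2.1]decan-4-ol F6. CBr4 and P(n-C8H17)3 in toluene at 70 °C then replace the hydroxyl with inversion and return to the route at 23.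

Step 15 (epoxide opening by the enynyllithium). The organolithium may eliminate HBr from the secondary bromide or the exchange may be incomplete. The fallback brings in the side chain as a plain allyl group and builds the enyne afterwards; it sets out from 14. CH2=CHMgBr with CuI (cat.) in THF at −40 °C opens the epoxide to (1S)-1-[(2S,4Z,7S,8R)-7-bromo-8-ethyl-3,6,7,8-tetrahydro-2H-oxocin-2-yl]but-3-en-1-ol F7. NBS bromoetherification on the more electron-rich ring alkene gives (1S,3R,4S,6S,7S,9S)-9-allyl-4,6-dibromo-3-ethyl-2,8-dioxabicyclo[5.2.1]decane F8. Cross-metathesis with crotonaldehyde (second-generation Grubbs catalyst, CH2Cl2, 40 °C) gives (2E)-4-[(1S,3R,4S,6S,7S,9S)-4,6-dibromo-3-ethyl-2,8-dioxabicyclo[5.2.1]decan-9-yl]but-2-enal F9. Colvin homologation with Me3SiCHN2 and LiN(i-Pr)2 in THF (−78 → 0 °C) returns to the route at 23.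

**Further compounds**

F1 | step 7 | (S)-2-bromobutanoic acid | CC[C@H](Br)C(=O)O
F2 | step 7 | (2R)-2-{[(1S)-1-[(2S)-oxiran-2-yl]but-3-en-1-yl]oxy}butanoic acid | CC[C@@H](O[C@@H](CC=C)[C@@H]1CO1)C(=O)O
F3 | step 10 | (2R,3R,5Z,8S)-2-ethyl-8-[(2S)-oxiran-2-yl]-3,4,7,8-tetrahydro-2H-oxocin-3-ol | CC[C@@H]1[C@H](O)C/C=C\C[C@H](O1)[C@@H]2CO2
F4 | step 10 | (2R,3R,5Z,8S)-2-ethyl-8-[(1S,3E)-1-hydroxy-6-(trimethylsilyl)hex-3-en-5-yn-1-yl]-3,4,7,8-tetrahydro-2H-oxocin-3-ol | CC[C@@H]1[C@H](O)C/C=C\C[C@H](O1)[C@@H](O)C/C=C/C#C[Si](C)(C)C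
F5 | step 10 | (2R,3R,5Z,8S)-2-ethyl-8-[(1S,3E)-1-hydroxyhex-3-en-5-yn-1-yl]-3,4,7,8-tetrahydro-2H-oxocin-3-ol | CC[C@@H]1[C@H](O)C/C=C\C[C@H](O1)[C@@H](O)C/C=C/C#C
F6 | step 10 | (1S,3R,4R,6S,7S,9S)-6-bromo-3-ethyl-9-[(2E)-pent-2-en-4-yn-1-yl]-2,8-dioxabicyclo[5.2.1]decan-4-ol | C#C/C=C/C[C@@H]1O[C@H]2C[C@@H]1O[C@H](CC)[C@H](O)C[C@@H]2Br
F7 | step 15 | (1S)-1-[(2S,4Z,7S,8R)-7-bromo-8-ethyl-3,6,7,8-tetrahydro-2H-oxocin-2-yl]but-3-en-1-ol | CC[C@@H]1[C@@H](Br)C/C=C\C[C@H](O1)[C@@H](O)CC=C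
F8 | step 15 | (1S,3R,4S,6S,7S,9S)-9-allyl-4,6-dibromo-3-ethyl-2,8-dioxabicyclo[5.2.1]decane | C=CC[C@@H]1O[C@H]2C[C@@H]1O[C@H](CC)[C@@H](Br)C[C@@H]2Br
F9 | step 15 | (2E)-4-[(1S,3R,4S,6S,7S,9S)-4,6-dibromo-3-ethyl-2,8-dioxabicyclo[5.2.1]decan-9-yl]but-2-enal | O=C/C=C/C[C@@H]1O[C@H]2C[C@@H]1O[C@H](CC)[C@@H](Br)C[C@@H]2Br
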